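The ochre run reaches 46.2% of the solid substrate at 15.0 min, then reads 46.6% and 48.7%, a flat stretch with a mean of 47.2%. Measured against that mean, the 8.00 min reading gives a half-life of about 3.25 min for the rise. The 30 min of this flask is far longer than that, about 9.23 half-lives, so the reckoning here expects the rise to be over by then.

common to all: solid substrate 0.16 M; partner 0.152 M; temperature 70 °C
- ochre: the very flask that is asked about, followed so far
- flask: time 30 min

ochre run (percent of the solid substrate charged): time / min: single product / % = 2.50: 16.3; 8.00: 38.6; 15.0: 46.2; 20.0: 46.6; 30.0: 48.7

(each reading ± 1 percentage point)

* single product, in percent of the solid substrate first charged, at 30 min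
* the remedy with the largest gain of single product, or "none" below 2 percentage points (zeta / gamma / beta / delta / none)
* single product present, with what was taken out counted in, in percent of the solid substrate first charged, after gamma
* single product present, with what was taken out counted in, in percent of the solid substrate first charged, after delta

- zeta: at 30 min add partner, 100% of the amount charged, then wait 1.0 h
- gamma: change nothing and wait 1.0 h more
- beta: at 30 min raise the temperature by 25 K, then wait 1.0 h
- delta: at 30 min take out 90% of the single product then present, then wait 1.0 h

- given per volume of solution although it is solid: solid substrate
- single product taken out counts as made
- the numbers in the tables scatter by 1 percentage point (one standard deviation)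
- at the start none of the solid substrate is in solution
- the earlier runs do not show what temperature does; that part of a forecast is a guess
- additions bring no volume worth counting

The charges and the flat stretch fold into one number, the partner yield 0.496: single product found per partner charged. About half of the partner charge therefore stands as single product. The reckoning here commits to 47.2% now. Gamma and delta leave c(partner) as it was, so both stay near 47.2%, while zeta raises c(partner) and is the choice. One number is not enough, though. No reading shows partner, so the partner yield cannot say whether the other half of the charge is still in solution or spent, and the size of zeta stays open.

The forecast gives 48% now, zeta as best, 48.8% after gamma and 65% after delta, holding that “equilibrium is the likeliest reading”. On delta it stands 18 percentage points above the reckoning here.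

The flask gives 48.1% at 30 min. Zeta gains 8.9 points, more than any other remedy, so the best is zeta. Gamma ends at 48.6% and delta at 48.6%.

    solid substrate ⇌ starting material, rate k1*(cs1 - [starting material]) while solid is left; crystals form when [starting material] > cs1 (solubility = 0.110 M, k = 1.10 min⁻¹)
    starting material + partner → other mono adduct (k = 0.705 M⁻¹ min⁻¹, Ea = 69.0 kJ mol⁻¹)
    starting material + partner → single product (k = 1.27 M⁻¹ min⁻¹, Ea = 74.0 kJ mol⁻¹)
    partner + single product → double product (k = 0.0226 M⁻¹ min⁻¹, Ea = 94.0 kJ mol⁻¹)
    partner + other mono adduct → double product (k = 2.73 M⁻¹ min⁻¹, Ea = 65.0 kJ mol⁻¹)
    (constants at 70 °C)

At 30 min the flask holds 1.3% of its partner charge. The partner yield turns that remainder into 0.598% of the solid substrate, and gamma gains 0.48 points. A neighbouring flask carries 0.27 M of solid substrate against the same 0.152 M of partner, and in that flask partner is the limiting reagent. The same partner yield gives 27.9% of its solid substrate as single product, and the neighbouring flask stands at 30.1%. In the neighbouring flask partner is down to 0.0467% of its charge, while starting material holds 40.7% of the solid substrate charged.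

Readings and results were generated by integration with made-up constants; noise was put on by code.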